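**Retrosynthetic overview** (germacrane numbering; ring A = ten-membered carbocycle C1–C10, ring B = α-methylene-γ-lactone O–C6–C7–C11–C12)
1. Endgame: C8 angeloylation, then acid removal of a C1/C10 acetonide and a C3 silyl ether.
2. Key disconnection C7–C8: C8 is a carbinol carbon bonded to C7, the allylic position of the exocyclic C11=C13 methylene of ring B (a homoallylic alcohol). Ring A is therefore closed by CrCl2-mediated intramolecular allylation of a C8 aldehyde by the 3-(bromomethyl)but-2-enolide unit C13–C11=C7, which also sets C7 and C8 and unveils the exocyclic methylene.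
3. Ring B is made first, by ring-closing metathesis of a 2-(bromomethyl)acrylate on the C6 oxygen with a C7 vinyl group; the Z C4=C5 alkene and a temporary cis-dioxolane on C1/C10 fold the open chain.
4. Open chain: C2–C3 boron aldol between a methyl ketone (C1, C2, C8–C10; C10 from a Cu-catalysed Mukaiyama aldol on butane-2,3-dione) and a Z-enal (C3–C7; C6 from (R)-but-3-ene-1,2-diol, Z-alkene by Still–Gennari olefination), then 1,3-anti reduction for C1.
5. Order of ring formation: temporary dioxolane (step 12), ring B (step 16), ring A (step 17).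

Key step: step 17

Assumption: the ligand antipode in step 8 and the borane antipode in step 9 are named for the facial senses expected from the pyruvate ester and methyl ketone precedents of these reagent classes; should either prove opposite, the mirror-image ligand or borane is used with no other change.

**Route**

Step 1
Reactants: 1 (R)-but-3-ene-1,2-diol; 2 4-methoxybenzaldehyde dimethyl acetal
Product: 3 (4R)-2-(4-methoxyphenyl)-4-vinyl-1,3-dioxolane (mixture of epimers at C2)
Conditions: PPTS (cat.), CH2Cl2, rt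
Reagents that add atoms: none
Why: Acid-catalysed transacetalisation of the 1,2-diol; the stereocentre (C6 of the target) is not involved.

Step 2
Reactants: 3 (4R)-2-(4-methoxyphenyl)-4-vinyl-1,3-dioxolane
Product: 4 (2R)-2-[(4-methoxybenzyl)oxy]but-3-en-1-ol
Conditions: iBu2AlH (DIBAL-H), CH2Cl2, −78 to 0 °C
Reagents that add atoms: none
Why: Regioselective reductive opening of a p-methoxybenzylidene acetal: the aluminium hydride binds the less hindered primary oxygen and cleaves that C–O bond, which should leave the PMB group on the secondary oxygen.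

Step 3
Reactants: 4 (2R)-2-[(4-methoxybenzyl)oxy]but-3-en-1-ol
Product: 5 (2R)-2-[(4-methoxybenzyl)oxy]but-3-enal
Conditions: Dess–Martin periodinane, pyridine, CH2Cl2, 0 °C; used crude
Reagents that add atoms: none
Why: Dess–Martin oxidation under buffered, non-basic conditions, so that the α-alkoxy β,γ-unsaturated aldehyde should neither epimerise nor move into conjugation.

Step 4
Reactants: 5 (2R)-2-[(4-methoxybenzyl)oxy]but-3-enal; 6 ethyl 2-[bis(2,2,2-trifluoroethoxy)phosphoryl]propanoate
Product: 8 ethyl (2Z,4R)-4-[(4-methoxybenzyl)oxy]-2-methylhexa-2,5-dienoate, via potassium phosphonate carbanion 7 (not isolated)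
Conditions: KN(SiMe3)2 (KHMDS), 18-crown-6, THF, −78 °C; then 5
Reagents that add atoms: none
Why: Still–Gennari olefination: the trifluoroethyl phosphonate eliminates fast from the kinetic adduct and should give the (Z)-2-methyl enoate, in which C6 and C3 are cis as in the target.

Step 5
Reactants: 8 ethyl (2Z,4R)-4-[(4-methoxybenzyl)oxy]-2-methylhexa-2,5-dienoate
Product: 9 (2Z,4R)-4-[(4-methoxybenzyl)oxy]-2-methylhexa-2,5-dien-1-ol
Conditions: iBu2AlH (2.5 equiv), CH2Cl2, −78 °C
Reagents that add atoms: none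
Why: 1,2-Reduction of the enoate by the aluminium hydride to the allylic alcohol with retention of the alkene geometry.

Step 6
Reactants: 9 (2Z,4R)-4-[(4-methoxybenzyl)oxy]-2-methylhexa-2,5-dien-1-ol
Product: 10 (2Z,4R)-4-[(4-methoxybenzyl)oxy]-2-methylhexa-2,5-dienal
Conditions: Dess–Martin periodinane, pyridine, CH2Cl2, 0 °C
Reagents that add atoms: none
Why: Dess–Martin oxidation of the allylic alcohol, mild enough under pyridine buffering to keep the Z geometry of the enal.

Step 7
Reactants: 11 S-tert-butyl ethanethioate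
Product: 13 tert-butyl 1-(trimethylsilyloxy)ethenyl sulfide, via lithium enolate 12 (not isolated)
Conditions: LiN(iPr)2 (LDA), THF, −78 °C; then Me3SiCl
Reagents that add atoms: chlorotrimethylsilane, C[Si](C)(C)Cl
Why: Kinetic enolisation of the thioester and O-silylation should give the silyl ketene thioacetal needed as Mukaiyama aldol donor.

Step 8
Reactants: 13 tert-butyl 1-(trimethylsilyloxy)ethenyl sulfide; 14 butane-2,3-dione
Product: 15 S-tert-butyl (3R)-3-methyl-4-oxo-3-[(trimethylsilyl)oxy]pentanethioate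
Conditions: Cu(OTf)2 (10 mol %), (R,R)-2,2′-isopropylidenebis(4-tert-butyl-2-oxazoline) (11 mol %), THF, −78 °C; non-acidic work-up
Reagents that add atoms: none
Why: Catalytic enantioselective Mukaiyama aldol addition to a chelating 1,2-dicarbonyl compound: the diketone binds divalent copper in a bidentate way, a tert-butyl group of the ligand shields one carbonyl face and silyl transfer releases the silyl ether, which should set C10 as (R).

Step 9
Reactants: 15 S-tert-butyl (3R)-3-methyl-4-oxo-3-[(trimethylsilyl)oxy]pentanethioate; 10 (2Z,4R)-4-[(4-methoxybenzyl)oxy]-2-methylhexa-2,5-dienal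
Product: 17 S-tert-butyl (3R,6S,7Z,9R)-6-hydroxy-9-[(4-methoxybenzyl)oxy]-3,7-dimethyl-4-oxo-3-[(trimethylsilyl)oxy]undeca-7,10-dienethioate, via boron enolate 16 (not isolated)
Conditions: (+)-Ipc2BCl, Et3N, Et2O, 0 °C; then 10, −78 to −20 °C; then H2O2, MeOH, pH 7 buffer, 0 °C
Reagents that add atoms: none
Why: Paterson boron aldol of a methyl ketone: only the methyl group is enolised (the thioester α-CH2 is neopentylic), and the isopinocampheyl ligands should direct the enolate to the Si face of the enal, setting C3 as (S).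

Step 10
Reactants: 17 β-hydroxy ketone from step 9
Product: 18 S-tert-butyl (3R,4S,6S,7Z,9R)-4,6-dihydroxy-9-[(4-methoxybenzyl)oxy]-3,7-dimethyl-3-[(trimethylsilyl)oxy]undeca-7,10-dienethioate
Conditions: Me4NBH(OAc)3, MeCN/AcOH (1:1), −30 °C
Reagents that add atoms: none
Why: Evans–Saksena reduction: the C3 hydroxyl binds boron and delivers hydride intramolecularly through a chair transition state, which should set C1 anti to C3 regardless of the neighbouring quaternary centre.

Step 11
Reactants: 18 anti-1,3-diol from step 10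
Product: 19 S-tert-butyl (3R,4S,6S,7Z,9R)-6-[(tert-butyldimethylsilyl)oxy]-4-hydroxy-9-[(4-methoxybenzyl)oxy]-3,7-dimethyl-3-[(trimethylsilyl)oxy]undeca-7,10-dienethioate
Conditions: TBSCl, imidazole, DMF, 0 °C
Reagents that add atoms: tert-butyldimethylsilyl chloride, CC(C)(C)[Si](C)(C)Cl
Why: Kinetically selective silyl ether formation: the allylic C3 carbinol should react, while the C1 carbinol next to the fully substituted, silyloxy-bearing C10 is too hindered.

Step 12
Reactants: 19 mono-TBS ether from step 11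
Product: 21 S-tert-butyl 2-[(4R,5S)-5-{(2S,3Z,5R)-2-[(tert-butyldimethylsilyl)oxy]-5-[(4-methoxybenzyl)oxy]-3-methylhepta-3,6-dien-1-yl}-2,2,4-trimethyl-1,3-dioxolan-4-yl]ethanethioate, via desilylated diol 20 (not isolated)
Conditions: PPTS, MeOH, rt; evaporate; then 2,2-dimethoxypropane, PPTS, acetone, rt
Reagents that add atoms: 2,2-dimethoxypropane, COC(C)(C)OC
Why: Acid-catalysed methanolysis of the tertiary trimethylsilyl ether, then acetonide formation (transketalisation) on the only free diol, giving the cis-dioxolane on C1/C10 while the TBS and PMB ethers should survive PPTS.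

Step 13
Reactants: 21 acetonide thioester from step 12
Product: 22 2-[(4R,5S)-5-{(2S,3Z,5R)-2-[(tert-butyldimethylsilyl)oxy]-5-[(4-methoxybenzyl)oxy]-3-methylhepta-3,6-dien-1-yl}-2,2,4-trimethyl-1,3-dioxolan-4-yl]acetaldehyde
Conditions: iBu2AlH (1.2 equiv), CH2Cl2, −78 °C
Reagents that add atoms: none
Why: Partial reduction of the thioester by the aluminium hydride through a tetrahedral intermediate that is stable at −78 °C should give the C8 aldehyde; no other carbonyl group is present at this stage.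

Step 14
Reactants: 22 aldehyde from step 13
Product: 23 2-[(4R,5S)-5-{(2S,3Z,5R)-2-[(tert-butyldimethylsilyl)oxy]-5-hydroxy-3-methylhepta-3,6-dien-1-yl}-2,2,4-trimethyl-1,3-dioxolan-4-yl]acetaldehyde
Conditions: DDQ (1.2 equiv), CH2Cl2/pH 7 buffer, 0 °C
Reagents that add atoms: none
Why: Oxidative cleavage of the PMB ether by DDQ; buffering, low temperature and limited oxidant should spare the liberated bis-allylic C6 carbinol, the silyl ether and the acetonide.

Step 15
Reactants: 23 C6 alcohol from step 14; 24 2-(bromomethyl)prop-2-enoic acid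
Product: 25 (3R,4Z,6S)-6-[(tert-butyldimethylsilyl)oxy]-5-methyl-7-[(4S,5R)-2,2,5-trimethyl-5-(2-oxoethyl)-1,3-dioxolan-4-yl]hepta-1,4-dien-3-yl 2-(bromomethyl)prop-2-enoate
Conditions: DCC, DMAP (5 mol %), CH2Cl2, 0 °C
Reagents that add atoms: none
Why: Steglich esterification of the only free hydroxyl; catalytic DMAP at 0 °C limits attack on the allylic bromide.

Step 16
Reactants: 25 acrylate ester from step 15
Product: 26 (5S)-3-(bromomethyl)-5-[(1Z,3S)-3-[(tert-butyldimethylsilyl)oxy]-2-methyl-4-[(4S,5R)-2,2,5-trimethyl-5-(2-oxoethyl)-1,3-dioxolan-4-yl]but-1-en-1-yl]furan-2(5H)-one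
Conditions: Hoveyda–Grubbs second-generation catalyst RuCl2(H2IMes)(=CH-C6H4-2-OiPr) (10 mol %), toluene (0.005 M), 80 °C
Reagents that add atoms: none
Why: Ring-closing metathesis of an acrylate ester of an allylic alcohol to a but-2-enolide: the catalyst should load on the terminal C7 vinyl group and close five-membered ring B onto the 1,1-disubstituted acrylate with loss of ethene, the trisubstituted C4=C5 alkene being inert.

Step 17
Reactants: 26 bromomethyl butenolide aldehyde from step 16
Product: 28 (1S,3S,6S,7S,8R,10R)-3-[(tert-butyldimethylsilyl)oxy]-8-hydroxy-1,10-(isopropylidenedioxy)germacra-4(Z),11(13)-dien-12,6-olide, via allylchromium dichloride 27 (not isolated)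
Conditions: CrCl2 (10 equiv), THF, rt; 26 added by syringe pump (final 0.002 M)
Reagents that add atoms: none
Why: Two one-electron reductions by CrCl2 should turn the allylic bromide into an allyl species of trivalent chromium at C13 (27), which adds through its γ-carbon C7 to the chromium-bound C8 aldehyde in a six-membered Zimmerman–Traxler chair (SE2′), so that the C7–C8 bond, both new stereocentres and the exocyclic C11=C13 methylene arise together; the closest known reaction type is the intramolecular Nozaki–Hiyama allylation of ω-formyl 2-(bromomethyl)alk-2-enoates used to close ten-membered germacranolide carbocycles, together with intermolecular Barbier allylations of 3-(bromomethyl)butenolides. Ring A closes in a 10-exo-trig mode with respect to the C8 carbonyl. C7 is controlled by the C6 stereocentre: the aldehyde should reach C7 on the butenolide face opposite to the C5 alkenyl substituent, which is also the only way to avoid a third cisoid torsion in the ten-membered ring, giving the trans-fused lactone. C8 is controlled by the chair: the allyl unit has fixed geometry (C6 trans to the CH2Cr group, enforced by ring B) and the aldehyde substituent C9 should sit equatorial, which gives the anti relationship of C8–O and C7–C6 needed for (7S,8R). The step needs γ- over α-attack (secured by the cyclic transition state), intra- over intermolecular addition (secured by slow addition at high dilution and by the Z C4=C5 alkene and the cis-dioxolane, which fold the chain) and chemoselectivity (CrCl2 leaves lactone, silyl ether and acetonide untouched, and the alkoxide of trivalent chromium is too weakly nucleophilic to translactonise to the 8,12-olide).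

Step 18
Reactants: 28 macrocyclic alcohol from step 17; 29 angelic acid ((Z)-2-methylbut-2-enoic acid); 30 2,4,6-trichlorobenzoyl chloride
Product: 32 (1S,3S,6S,7S,8R,10R)-8-[(Z)-2-methylbut-2-enoyloxy]-3-[(tert-butyldimethylsilyl)oxy]-1,10-(isopropylidenedioxy)germacra-4(Z),11(13)-dien-12,6-olide, via mixed anhydride 31 (not isolated)
Conditions: 29, 30, Et3N (1 equiv), toluene, rt; then 28, 70 °C
Reagents that add atoms: none
Why: Yamaguchi-type esterification through the mixed anhydride without a nucleophilic catalyst, the established way to transfer an angeloyl group without Z-to-E isomerisation to the tiglate; only the C8 hydroxyl is free.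

Step 19
Reactants: 32 protected angelate from step 18
Product: 33 CNP0249520.1, (1S,3S,6S,7S,8R,10R)-8-angeloyloxy-1,3,10-trihydroxygermacra-4(Z),11(13)-dien-12,6-olide
Conditions: TFA/H2O/THF (1:1:3), 0 °C to rt
Reagents that add atoms: none
Why: Acid hydrolysis should cleave the dioxolane and the allylic silyl ether in one operation, while the angelate, the lactone and the exocyclic methylene are stable to cold aqueous acid.

**Compound list**

1 | (R)-but-3-ene-1,2-diol | C=C[C@@H](O)CO | starting material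
2 | 4-methoxybenzaldehyde dimethyl acetal | COc1ccc(C(OC)OC)cc1 | starting material
3 | (4R)-2-(4-methoxyphenyl)-4-vinyl-1,3-dioxolane (epimers at C2) | C=C[C@@H]1COC(c2ccc(OC)cc2)O1 | intermediate
4 | (2R)-2-[(4-methoxybenzyl)oxy]but-3-en-1-ol | C=C[C@@H](OCc1ccc(OC)cc1)CO | intermediate
5 | (2R)-2-[(4-methoxybenzyl)oxy]but-3-enal | C=C[C@@H](OCc1ccc(OC)cc1)C=O | intermediate
6 | ethyl 2-[bis(2,2,2-trifluoroethoxy)phosphoryl]propanoate | CCOC(=O)C(C)P(=O)(OCC(F)(F)F)OCC(F)(F)F | starting material
7 | potassium carbanion of phosphonate 6 | [K+].CCOC(=O)[C-](C)P(=O)(OCC(F)(F)F)OCC(F)(F)F | intermediate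
8 | ethyl (2Z,4R)-4-[(4-methoxybenzyl)oxy]-2-methylhexa-2,5-dienoate | CCOC(=O)/C(C)=C\[C@H](OCc1ccc(OC)cc1)C=C | intermediate
9 | (2Z,4R)-4-[(4-methoxybenzyl)oxy]-2-methylhexa-2,5-dien-1-ol | OC/C(C)=C\[C@H](OCc1ccc(OC)cc1)C=C | intermediate
10 | (2Z,4R)-4-[(4-methoxybenzyl)oxy]-2-methylhexa-2,5-dienal | O=C/C(C)=C\[C@H](OCc1ccc(OC)cc1)C=C | intermediate
11 | S-tert-butyl ethanethioate | CC(=O)SC(C)(C)C | starting material
12 | lithium enolate of 11 | [Li+].C=C([O-])SC(C)(C)C | intermediate
13 | tert-butyl 1-(trimethylsilyloxy)ethenyl sulfide | C=C(O[Si](C)(C)C)SC(C)(C)C | intermediate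
14 | butane-2,3-dione | CC(=O)C(C)=O | starting material
15 | S-tert-butyl (3R)-3-methyl-4-oxo-3-[(trimethylsilyl)oxy]pentanethioate | CC(=O)[C@](C)(O[Si](C)(C)C)CC(=O)SC(C)(C)C | intermediate
16 | diisopinocampheylboron enolate of 15 | C=C(OB([C@H]1C[C@H]2C[C@@H]([C@@H]1C)C2(C)C)[C@H]1C[C@H]2C[C@@H]([C@@H]1C)C2(C)C)[C@](C)(O[Si](C)(C)C)CC(=O)SC(C)(C)C | intermediate
17 | S-tert-butyl (3R,6S,7Z,9R)-6-hydroxy-9-[(4-methoxybenzyl)oxy]-3,7-dimethyl-4-oxo-3-[(trimethylsilyl)oxy]undeca-7,10-dienethioate | C=C[C@@H](OCc1ccc(OC)cc1)/C=C(/C)[C@@H](O)CC(=O)[C@](C)(O[Si](C)(C)C)CC(=O)SC(C)(C)C | intermediate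
18 | S-tert-butyl (3R,4S,6S,7Z,9R)-4,6-dihydroxy-9-[(4-methoxybenzyl)oxy]-3,7-dimethyl-3-[(trimethylsilyl)oxy]undeca-7,10-dienethioate | C=C[C@@H](OCc1ccc(OC)cc1)/C=C(/C)[C@@H](O)C[C@H](O)[C@](C)(O[Si](C)(C)C)CC(=O)SC(C)(C)C | intermediate
19 | 6-O-TBS ether of 18 | C=C[C@@H](OCc1ccc(OC)cc1)/C=C(/C)[C@@H](O[Si](C)(C)C(C)(C)C)C[C@H](O)[C@](C)(O[Si](C)(C)C)CC(=O)SC(C)(C)C | intermediate
20 | S-tert-butyl (3R,4S,6S,7Z,9R)-6-[(tert-butyldimethylsilyl)oxy]-3,4-dihydroxy-9-[(4-methoxybenzyl)oxy]-3,7-dimethylundeca-7,10-dienethioate | C=C[C@@H](OCc1ccc(OC)cc1)/C=C(/C)[C@@H](O[Si](C)(C)C(C)(C)C)C[C@H](O)[C@](C)(O)CC(=O)SC(C)(C)C | intermediate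
21 | S-tert-butyl 2-[(4R,5S)-5-{(2S,3Z,5R)-2-[(tert-butyldimethylsilyl)oxy]-5-[(4-methoxybenzyl)oxy]-3-methylhepta-3,6-dien-1-yl}-2,2,4-trimethyl-1,3-dioxolan-4-yl]ethanethioate | C=C[C@@H](OCc1ccc(OC)cc1)/C=C(/C)[C@@H](O[Si](C)(C)C(C)(C)C)C[C@@H]1OC(C)(C)O[C@]1(C)CC(=O)SC(C)(C)C | intermediate
22 | 2-[(4R,5S)-5-{(2S,3Z,5R)-2-[(tert-butyldimethylsilyl)oxy]-5-[(4-methoxybenzyl)oxy]-3-methylhepta-3,6-dien-1-yl}-2,2,4-trimethyl-1,3-dioxolan-4-yl]acetaldehyde | C=C[C@@H](OCc1ccc(OC)cc1)/C=C(/C)[C@@H](O[Si](C)(C)C(C)(C)C)C[C@@H]1OC(C)(C)O[C@]1(C)CC=O | intermediate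
23 | 2-[(4R,5S)-5-{(2S,3Z,5R)-2-[(tert-butyldimethylsilyl)oxy]-5-hydroxy-3-methylhepta-3,6-dien-1-yl}-2,2,4-trimethyl-1,3-dioxolan-4-yl]acetaldehyde | C=C[C@@H](O)/C=C(/C)[C@@H](O[Si](C)(C)C(C)(C)C)C[C@@H]1OC(C)(C)O[C@]1(C)CC=O | intermediate
24 | 2-(bromomethyl)prop-2-enoic acid | C=C(CBr)C(=O)O | starting material
25 | (3R,4Z,6S)-6-[(tert-butyldimethylsilyl)oxy]-5-methyl-7-[(4S,5R)-2,2,5-trimethyl-5-(2-oxoethyl)-1,3-dioxolan-4-yl]hepta-1,4-dien-3-yl 2-(bromomethyl)prop-2-enoate | C=C[C@@H](OC(=O)C(=C)CBr)/C=C(/C)[C@@H](O[Si](C)(C)C(C)(C)C)C[C@@H]1OC(C)(C)O[C@]1(C)CC=O | intermediate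
26 | (5S)-3-(bromomethyl)-5-[(1Z,3S)-3-[(tert-butyldimethylsilyl)oxy]-2-methyl-4-[(4S,5R)-2,2,5-trimethyl-5-(2-oxoethyl)-1,3-dioxolan-4-yl]but-1-en-1-yl]furan-2(5H)-one | O=C1O[C@@H](/C=C(/C)[C@@H](O[Si](C)(C)C(C)(C)C)C[C@@H]2OC(C)(C)O[C@]2(C)CC=O)C=C1CBr | intermediate
27 | allylchromium dichloride from 26 (trivalent chromium at C13, solvent ligands omitted) | O=C1O[C@@H](/C=C(/C)[C@@H](O[Si](C)(C)C(C)(C)C)C[C@@H]2OC(C)(C)O[C@]2(C)CC=O)C=C1C[Cr](Cl)Cl | intermediate
28 | (1S,3S,6S,7S,8R,10R)-3-[(tert-butyldimethylsilyl)oxy]-8-hydroxy-1,10-(isopropylidenedioxy)germacra-4(Z),11(13)-dien-12,6-olide | C=C1C(=O)O[C@H]2/C=C(/C)[C@@H](O[Si](C)(C)C(C)(C)C)C[C@@H]3OC(C)(C)O[C@]3(C)C[C@@H](O)[C@H]12 | intermediate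
29 | angelic acid, (Z)-2-methylbut-2-enoic acid | C/C=C(/C)C(=O)O | starting material
30 | 2,4,6-trichlorobenzoyl chloride | O=C(Cl)c1c(Cl)cc(Cl)cc1Cl | starting material
31 | angelic 2,4,6-trichlorobenzoic anhydride | C/C=C(/C)C(=O)OC(=O)c1c(Cl)cc(Cl)cc1Cl | intermediate
32 | 8-O-angeloyl derivative of 28 | C=C1C(=O)O[C@H]2/C=C(/C)[C@@H](O[Si](C)(C)C(C)(C)C)C[C@@H]3OC(C)(C)O[C@]3(C)C[C@@H](OC(=O)/C(C)=C\C)[C@H]12 | intermediate
33 | CNP0249520.1, (1S,3S,6S,7S,8R,10R)-8-angeloyloxy-1,3,10-trihydroxygermacra-4(Z),11(13)-dien-12,6-olide | C=C1C(=O)O[C@H]2/C=C(/C)[C@@H](O)C[C@H](O)[C@](C)(O)C[C@@H](OC(=O)/C(C)=C\C)[C@H]12 | target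

**Step count**

Total step count: 19. Longest linear sequence: 17 steps (steps 1–6 and 9–19, from 1); steps 7–8 form the second branch.

**Steps most likely to fail**

Step 17 (closure of ring A). Intermolecular allylation to oligomers may outrun the entropically costly ten-membered closure, or the aldehyde may react through its other face and give the C8 epimer. The fallback closes the same bond with inverted polarity at both ends. It sets out from 26: exchange of bromide for acetate (AgOAc, acetone, rt) should give the acetoxymethyl butenolide aldehyde F1. Treatment with SmI2 (2.5 equiv) and t-BuOH in THF at −78 °C under high dilution should form the C8 ketyl radical anion, which adds to C7, the β-carbon of the butenolide (ketyl–olefin coupling). The resulting enolate of trivalent samarium then expels acetate from C13 (E1cB) to unveil the exocyclic methylene. The route is rejoined at 28.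

Step 16 (ring-closing metathesis). The allylic bromide may deactivate the ruthenium carbene, or the electron-poor 1,1-disubstituted acrylate may engage too slowly, so that the bromide is lost before ring B forms. The fallback brings the bromide in after the metathesis. It sets out from 23: Steglich esterification with the known 2-{[(triethylsilyl)oxy]methyl}prop-2-enoic acid should give the silyloxymethyl acrylate F2, and ring-closing metathesis under the step 16 conditions the silyloxymethyl butenolide F3. HF·pyridine/pyridine in THF at 0 °C should free the primary allylic alcohol F4 without touching the secondary TBS ether, the acetonide or the aldehyde. Corey–Kim bromination (NBS, Me2S, CH2Cl2, −20 °C; neutral and aldehyde-tolerant) returns to 26.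

Step 9 (aldol). Low or reversed facial selectivity at C3 would also misplace C1 in step 10. The fallback takes both carbinols from catalyst-controlled or hydroxyl-directed ketone reductions instead. It sets out from 15 and 10: the aldol is run with (c-Hex)2BCl/Et3N to give the β-hydroxy ketone F5 as a mixture of C3 epimers, which is silylated (TESCl, imidazole) to the triethylsilyl ether F6. Corey–Bakshi–Shibata reduction (BH3·SMe2, (R)-2-methyl-CBS-oxazaborolidine, THF, −20 °C; quaternary C10 as the large group) should set C1 in the carbinol F7. PPTS/MeOH removes both silyl groups to give the triol F8, and MnO2 oxidises only the allylic C3 carbinol to the enone diol F9. Me4NBH(OAc)3 then reduces the enone 1,3-anti under direction of the C1 hydroxyl to the single triol F10. C3-selective silylation as in step 11 gives 20, which is carried on to 21 as in step 12.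

Further compounds
F1 | step 17 | (5S)-3-(acetoxymethyl) analogue of 26 | O=C1O[C@@H](/C=C(/C)[C@@H](O[Si](C)(C)C(C)(C)C)C[C@@H]2OC(C)(C)O[C@]2(C)CC=O)C=C1COC(C)=O
F2 | step 16 | (3R,4Z,6S)-6-[(tert-butyldimethylsilyl)oxy]-5-methyl-7-[(4S,5R)-2,2,5-trimethyl-5-(2-oxoethyl)-1,3-dioxolan-4-yl]hepta-1,4-dien-3-yl 2-{[(triethylsilyl)oxy]methyl}prop-2-enoate | C=C[C@@H](OC(=O)C(=C)CO[Si](CC)(CC)CC)/C=C(/C)[C@@H](O[Si](C)(C)C(C)(C)C)C[C@@H]1OC(C)(C)O[C@]1(C)CC=O
F3 | step 16 | (5S)-3-{[(triethylsilyl)oxy]methyl} analogue of 26 | O=C1O[C@@H](/C=C(/C)[C@@H](O[Si](C)(C)C(C)(C)C)C[C@@H]2OC(C)(C)O[C@]2(C)CC=O)C=C1CO[Si](CC)(CC)CC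
F4 | step 16 | (5S)-3-(hydroxymethyl) analogue of 26 | O=C1O[C@@H](/C=C(/C)[C@@H](O[Si](C)(C)C(C)(C)C)C[C@@H]2OC(C)(C)O[C@]2(C)CC=O)C=C1CO
F5 | step 9 | S-tert-butyl (3R,7Z,9R)-6-hydroxy-9-[(4-methoxybenzyl)oxy]-3,7-dimethyl-4-oxo-3-[(trimethylsilyl)oxy]undeca-7,10-dienethioate (both C6 epimers) | C=C[C@@H](OCc1ccc(OC)cc1)/C=C(/C)C(O)CC(=O)[C@](C)(O[Si](C)(C)C)CC(=O)SC(C)(C)C
F6 | step 9 | 6-O-triethylsilyl ether of F5 (both C6 epimers) | C=C[C@@H](OCc1ccc(OC)cc1)/C=C(/C)C(O[Si](CC)(CC)CC)CC(=O)[C@](C)(O[Si](C)(C)C)CC(=O)SC(C)(C)C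
F7 | step 9 | S-tert-butyl (3R,4S,7Z,9R)-4-hydroxy-9-[(4-methoxybenzyl)oxy]-3,7-dimethyl-6-[(triethylsilyl)oxy]-3-[(trimethylsilyl)oxy]undeca-7,10-dienethioate (both C6 epimers) | C=C[C@@H](OCc1ccc(OC)cc1)/C=C(/C)C(O[Si](CC)(CC)CC)C[C@H](O)[C@](C)(O[Si](C)(C)C)CC(=O)SC(C)(C)C
F8 | step 9 | S-tert-butyl (3R,4S,7Z,9R)-3,4,6-trihydroxy-9-[(4-methoxybenzyl)oxy]-3,7-dimethylundeca-7,10-dienethioate (both C6 epimers) | C=C[C@@H](OCc1ccc(OC)cc1)/C=C(/C)C(O)C[C@H](O)[C@](C)(O)CC(=O)SC(C)(C)C
F9 | step 9 | S-tert-butyl (3R,4S,7Z,9R)-3,4-dihydroxy-9-[(4-methoxybenzyl)oxy]-3,7-dimethyl-6-oxoundeca-7,10-dienethioate | C=C[C@@H](OCc1ccc(OC)cc1)/C=C(/C)C(=O)C[C@H](O)[C@](C)(O)CC(=O)SC(C)(C)C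
F10 | step 9 | S-tert-butyl (3R,4S,6S,7Z,9R)-3,4,6-trihydroxy-9-[(4-methoxybenzyl)oxy]-3,7-dimethylundeca-7,10-dienethioate | C=C[C@@H](OCc1ccc(OC)cc1)/C=C(/C)[C@@H](O)C[C@H](O)[C@](C)(O)CC(=O)SC(C)(C)C
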